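The constants are made up; what happens was integrated by code.

These flasks are neighbours of one another: from theta through zeta to beta the scavenger charge climbs from 10.0 mM to 40.0 mM, and the other charges stay as they are.

    scavenger + released group → scavenged by-product (k1 = 10.6 M⁻¹ s⁻¹)
    coupling partner + released group ⇌ idle adduct, settled at all times (K2 = 67 M⁻¹)
    2 first chain carrier → ended chains (k3 = 4 × 10⁶ M⁻¹ s⁻¹)
    first chain carrier → ended carrier (k4 = 5.78 s⁻¹)
    released group → by-product carried off (k5 = 0.0392 s⁻¹)
    initiator → 2 initiating radical (k6 = 0.0337 s⁻¹)
    coupling partner → decomposed reagent (k7 = 0.0574 s⁻¹)
    coupling partner + first chain carrier → product + second chain carrier (k8 = 11900 M⁻¹ s⁻¹)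
    starting material + initiating radical → capped initiator + first chain carrier (k9 = 1.50 × 10⁵ M⁻¹ s⁻¹)
    starting material + second chain carrier → released group + first chain carrier (k10 = 96500 M⁻¹ s⁻¹)

all flasks: starting material 0.010 M; coupling partner 0.0120 M; initiator 1.1 mM; time 3.0 min

| charge | scavenger |
|---|---|
| theta | 10.0 mM |
| zeta | 20.0 mM |
| beta | 40.0 mM |

- part of the starting material that has reacted at the end, theta
- part of the starting material that has reacted at the end, zeta
- part of the starting material that has reacted at the end, beta
- what raising the concentration of scavenger from its lowest to its highest value here does to the part of the starting material that has reacted (changes below 5 percentage points count as none) (it rises / it falls / no change)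

- a species is counted by the starting material in it: one ended chains counts as two
- amounts and yields of released group count idle adduct too
- a doubled species enters its step squared and goes two at a time
- run time (theta): 3.0 min

**Two budgets.** You can count the consumption of starting material in two parts. Each radical from the initiator takes one starting material, and nearly all of the initiator breaks down within the run, so this part is worth 22.0% of c(starting material). Each turn of the chain takes one starting material and one coupling partner and gives one product, so the second part depends on how much coupling partner the chain gets. Scavenger meets released group, which carries no chain, so I give it no term, and I leave the idle adduct out of my reckoning as well.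

**Resting carrier.** At the charged amounts the first chain carrier is the resting state, because it waits on coupling partner at 143 s⁻¹ while the second chain carrier goes on at 965 s⁻¹. Setting radical supply equal to radical ending gives c(first chain carrier) of 2.70 × 10⁻⁶ M at the start, so coupling partner meets the chain at 0.0322 s⁻¹, slower than it decomposes at 0.0574 s⁻¹.

**Two ways.** If you freeze the carrier at that level, the two rates give a share of 35.9% and a conversion of 65.1%. If you let it fade, then pairwise ending outruns single ending at the start, so the carrier follows the square root of c(initiator) and falls at 0.0169 s⁻¹. Adding this fade to the losses gives 30.2%; this is the coupling share, the part of the charged coupling partner that ends as product. The two ways part, and the frozen one cheats, since it holds the carrier at its start value while the initiator falls with a half-life shorter than the run. I commit to the coupling share, which gives 58.3% for theta, zeta and beta alike.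

**The result.** The forecast gives 58%, 58.5% and 58.8% with no change, on the ground that “More scavenger barely matters.” The simulation gives 58.9% for theta, 59.0% for zeta and 59.0% for beta, a change of 0.14 percentage points, which counts as no change.

**Where it went.** In zeta at 0.148 min, decomposition used coupling partner 2.1 times as fast as the chain did. At the end of zeta, 0% of the coupling partner remains and 41% of the starting material stands unreacted, while product amounts to a share of 30.8% of the charged coupling partner. For a neighbour of zeta charged with 0.0072 M of coupling partner, the other charges and the time held, the coupling share of 30.2% gives 43.8% reacted, and the simulation gives 44.2%.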